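## Analysis of the target

The target is a naphthazarin, a 5,8-dihydroxy-1,4-naphthoquinone with quinoid ring A (C1–C4, C4a, C8a) and hydroquinoid ring B (C4a–C8a), and at C2 it carries a cyclobutane numbered here C1' (carbinol carbon, bonded to C2 and to the ester oxygen), C2' (gem-dimethyl carbon), C3' and C4' (methylenes). C1' is the only stereocentre; it is fully substituted, has the R configuration, and has no neighbouring stereocentre to relay from, so its absolute configuration must come from an external agent. The oxygen on C1' is acylated by angelic acid 16, the (Z)-2-methylbut-2-enoate, which isomerises easily to the E isomer under nucleophilic, acidic or prolonged basic conditions, and the alcohol that carries it is tertiary and flanked by a quaternary carbon and an ortho-substituted ring. The naphthazarin is redox-active, chelating, base-sensitive and tautomeric; it does not survive organometallic or alkoxide steps, and freeing its peri-hydroxyls from methyl ethers at the end is harsh. The C1' ester is tertiary and benzylic-type on a strained ring, so acids can ionise it, and one-electron oxidants open free 1-arylcyclobutanols. The difficulty is therefore threefold: a strained ring with a quaternary stereocentre that offers no handle, a hindered and geometrically labile ester, and a quinone that has to appear last. The strategy rests on one feature: C1' is a carbinol carbon next to methylene C4', so that, if C4' temporarily carries a hydroxyl, C1'–C4' is the central bond of a 1,2-diol and can be made by reductive coupling of an aryl ketone (C1') with a tethered aldehyde (C4'). That extra hydroxyl then serves as the handle for resolution before it is removed.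

## Retrosynthetic reasoning

**Ring B (25 ⇒ 20 + 22).** The bonds C4a–C5 and C8a–C8 are cut, so that C5–C8 and their two oxygens come from the symmetrical bis(silyloxy)furan 22 and the side-chain-bearing ring comes from benzoquinone 20. This cycloaddition delivers naphthazarin 25 at its final oxidation level with free hydroxyls. No demethylation follows, no regiochemical question arises, and the angelate is only a spectator. Furan 22 is traced to succinic anhydride 21.

**Quinone (20 ⇒ 19).** No skeletal bond is cut. The quinone is traced to the 1,4-dimethoxybenzene 19, because only the dimethyl ether tolerates the aryllithium, samarium, tin-radical and alkoxide chemistry that precedes it. The forward step is an oxidative demethylation that must spare the angelate.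

**Ester (19 ⇒ 15 + 16).** The acyl–oxygen bond is cut, giving tertiary cyclobutanol 15 and angelic acid 16. Esterification is placed before the oxidation for two reasons. A tertiary alkoxide can be used only while no quinone is present. The ester also protects the cyclobutanol against oxidative ring opening by the one-electron oxidant of the demethylation. The forward step must acylate a hindered alkoxide without loss of the Z geometry.

**C4' oxygen (15 ⇒ 14 ⇒ 12).** A hydroxyl is added retrosynthetically at C4', leading to the cis-diol 12 through thiocarbamate 14. The forward step is a radical deoxygenation that must remove the secondary oxygen and leave the tertiary benzylic one.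

**Absolute configuration (12 ⇒ 11 ⇒ 10).** Enantiopure diol 12 is traced through its monoacetate 11 to racemic cis-diol 10. A lipase can act at the secondary carbinol C4'. Because C4' and C1' are locked cis on the ring, selecting the configuration at C4' also selects C1'.

**Cyclobutane (10 ⇒ 9), the key disconnection.** The C1'–C4' bond is cut to give keto aldehyde 9, with the aryl ketone as C1' and the aldehyde as C4'. This is the only ring bond flanked by two oxygens. Cutting it reduces a strained ring with a quaternary carbinol to an open chain with no stereocentre. The forward reaction must close a four-membered ring reductively and set the two hydroxyls cis.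

**Chain (9 ⇒ 7 ⇒ 3 + 4, 3 ⇒ 1).** The aldehyde is traced to the terminal alkene of ketone 7. The aryl–carbonyl bond is then cut to aryl bromide 4 and the N-methoxy-N-methyl amide 3 of the commercial acid 1, whose quaternary carbon becomes C2'.

## Alternatives that were turned down

**Alternative 1: alkynyl benzocyclobutenone ring expansion.** The quinoid ring is cut at C1–C2 and traced to an arene-fused four-membered ketone.

- Forward key step: thermolysis of 8-{[(R)-2,2-dimethyl-1-(triethylsilyloxy)cyclobutyl]ethynyl}-8-hydroxy-2,5-dimethoxybicyclo[4.2.0]octa-1,3,5-trien-7-one A2 opens the cyclobutenone to an ortho-quinoid ketene. The ketene carbon bonds to the far alkyne carbon, the hydroxyl hydrogen moves to C3, and (R)-2-[2,2-dimethyl-1-(triethylsilyloxy)cyclobutyl]-5,8-dimethoxynaphthalene-1,4-dione A1 results.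
- For: it is convergent, fixes the position of the side chain on the quinone, needs no oxidant to create the quinone, and takes the cyclobutanol ready-made from (R)-[(1-ethynyl-2,2-dimethylcyclobutyl)oxy]triethylsilane A3. On these points it is stronger than the chosen route.
- Against: A3 is a tertiary propargylic carbinol with no second functional group near the stereocentre, so it must be made by enantioselective addition to a hindered ketone or resolved at a tertiary alcohol. A2 itself needs several steps, among them the construction of a strained ring fused to the arene. The ring-expansion intermediate can close to a five-membered ring when the alkyne terminus bears a bulky, non-stabilising tertiary alkyl group.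
- Endgame: from A1 two aryl methyl ethers must still be cleaved next to a quinone, and the tertiary alcohol must be unmasked and angeloylated when the ring can no longer tolerate an alkoxide.
- Comparison: the chosen route spends more steps on the four-membered ring, but it sets the stereocentre through a secondary hydroxyl, installs the angelate before any quinone exists, and never demethylates.

**Alternative 2: dimethoxybenzyne–furan cycloaddition.** The bonds C4–C4a and C1–C8a are cut.

- Forward key step: the aryne released by fluoride from 3,6-dimethoxy-2-(trimethylsilyl)phenyl trifluoromethanesulfonate A6 adds across the 2,5-positions of (R)-1-(furan-3-yl)-2,2-dimethylcyclobutyl (Z)-2-methylbut-2-enoate A5. The product is the 1,4-epoxide (R)-1-(5,8-dimethoxy-1,4-dihydro-1,4-epoxynaphthalen-2-yl)-2,2-dimethylcyclobutyl (Z)-2-methylbut-2-enoate A4, as both bridgehead epimers.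
- For: the key step is neutral and mild, it is the most convergent of all the routes, and the angelate is already in place on a small fragment. In this respect it is as good as the chosen route.
- Against: A4 is at the wrong oxidation level. The oxygen bridge must be opened, normally by acid through a cation next to an ionisable tertiary ester on a strained ring, and opening gives naphthol regioisomers. The ring must then be oxidised to the quinone and both methyl ethers removed. A5 is a handle-free tertiary carbinol like A3, and as a furyl carbinyl ester it is acid-labile.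
- Comparison: the chosen annulation is redox-neutral and ends directly at the free naphthazarin. It is less convergent, but it avoids three oxidation-state and deprotection steps on the most sensitive intermediate.

**Alternative 3: chromium carbene benzannulation.** Ring A is cut at C3–C4, C1–C2 and C1–C8a.

- Forward key step: pentacarbonyl{[2,5-bis(methoxymethoxy)phenyl](methoxy)methylidene}chromium A8 (zerovalent chromium) reacts with alkyne A3 in a Dötz benzannulation. The product is (R)-2-[2,2-dimethyl-1-(triethylsilyloxy)cyclobutyl]-4-methoxy-5,8-bis(methoxymethoxy)naphthalen-1-ol A7.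
- For: it is convergent, the bulky alkyne substituent is expected next to the new phenol, which is where the target has it, and the new ring arrives as a hydroquinone monoether that a mild oxidant converts to the quinone. The acetal protecting groups are easier to remove than methyl ethers, so on deprotection it is stronger than Alternatives 1 and 2.
- Against: the chromium is stoichiometric. The ortho-alkoxy group of A8 can chelate the metal and divert the annulation. A3 has a fully substituted propargylic carbon beside a gem-dimethyl group and is a very hindered insertion partner. The stereocentre problem of A3 remains.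
- Endgame: after A7 there are still oxidation, acid-mediated acetal removal, desilylation and a late angeloylation on a quinone-level intermediate.
- Comparison: the chosen route uses cheap stoichiometric reagents, has a resolvable intermediate, and needs no esterification after the quinone is formed. It is more linear.

Key step: step 4

**Assumptions.**
- The naphthazarin tautomers interconvert rapidly, so the product of step 12 and the structure drawn with the side chain on the quinoid ring are the same compound.
- The lipase is assumed to acylate the (R)-configured secondary carbinol, as the empirical size rule for secondary alcohols predicts. If it shows the opposite preference, the recovered diol is the wanted enantiomer and step 6 is omitted.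

## Route

**Step 1**
Reactants: 1 2,2-dimethylpent-4-enoic acid
Product: 3 N-methoxy-N,2,2-trimethylpent-4-enamide, via 2,2-dimethylpent-4-enoyl chloride 2 (not isolated)
Conditions: (COCl)2, cat. DMF, CH2Cl2, 0 °C → rt; concentrate; MeNHOMe·HCl, Et3N, CH2Cl2, 0 °C → rt
Reagents that add atoms: N,O-dimethylhydroxylamine hydrochloride, CNOC.Cl
Why: Amide formation through the acid chloride is reliable for an α,α-disubstituted acid, where direct coupling is slow; the terminal alkene is inert.

**Step 2**
Reactants: 4 1-bromo-2,5-dimethoxybenzene; 3 N-methoxy-N,2,2-trimethylpent-4-enamide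
Product: 7 1-(2,5-dimethoxyphenyl)-2,2-dimethylpent-4-en-1-one, via (2,5-dimethoxyphenyl)lithium 5 (not isolated), via lithium hemiaminal chelate 6 (not isolated)
Conditions: n-BuLi, THF, −78 °C; then 3, −78 → 0 °C; 1 M HCl
Reagents that add atoms: none
Why: Bromine–lithium exchange gives aryllithium 5, which adds once to the N-methoxy-N-methyl amide (Weinreb ketone synthesis); the chelated adduct 6 persists until the acidic quench, so double addition is not expected, and the ketone formed has no α-hydrogen.

**Step 3**
Reactants: 7 1-(2,5-dimethoxyphenyl)-2,2-dimethylpent-4-en-1-one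
Product: 9 4-(2,5-dimethoxyphenyl)-3,3-dimethyl-4-oxobutanal, via secondary ozonide 8 (not isolated)
Conditions: O3, CH2Cl2, −78 °C (Sudan Red 7B end point); PPh3, −78 °C → rt
Reagents that add atoms: ozone, O=[O+][O-]
Why: Ozonolysis with reductive work-up; the monosubstituted alkene reacts far faster than the acyl-deactivated dimethoxybenzene ring, and the dye marks the end point. The keto aldehyde cannot undergo Paal–Knorr condensation because the ketone has no α-hydrogen; it is used without delay.

**Step 4**
Reactants: 9 4-(2,5-dimethoxyphenyl)-3,3-dimethyl-4-oxobutanal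
Product: 10 cis-1-(2,5-dimethoxyphenyl)-4,4-dimethylcyclobutane-1,2-diol (racemate of the (1R,2R) and (1S,2S) forms)
Conditions: SmI2 (2.5 equiv), THF, −78 °C → rt, slow addition of 9 to high dilution; aq. Na2S2O3/NaHCO3
Reagents that add atoms: none
Why: SmI2 transfers one electron to the aryl ketone of 9, the more easily reduced carbonyl, giving a ketyl bound to trivalent samarium; the ketyl carbon C1' attacks the aldehyde carbon C4', held close by coordination of its oxygen to the same oxophilic metal, and a second equivalent of SmI2 reduces the resulting oxygen-centred radical at once so that the strained ring does not reopen. The nearest known reaction is the samarium diiodide pinacol cyclisation of 1,4-diketones and 1,4-keto aldehydes, which furnishes cyclobutane-1,2-diols with the two hydroxyls cis. The cyclobutane closes in a 4-exo-trig mode, the radical carbon C1' adding to the carbonyl carbon C4' with the oxygen exocyclic. C1' and C4' become stereocentres together: the samarium bridge between the two oxygens can span them only when they are cis, so the cis-diol is expected, while the absolute configuration is not controlled and 10 is racemic. If the aldehyde is reduced first, its ketyl adds to the ketone and the same diol results, so selectivity between the two carbonyls is not needed. The step does need cyclisation to win over simple reduction and over intermolecular coupling: the gem-dimethyl group at C2' folds the chain (gem-dialkyl effect) and leaves the ketone without enolisable hydrogens, no proton donor is present before work-up, and the substrate is added slowly at high dilution.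

**Step 5**
Reactants: 10 cis-1-(2,5-dimethoxyphenyl)-4,4-dimethylcyclobutane-1,2-diol (racemate)
Product: 11 (1R,2R)-2-(2,5-dimethoxyphenyl)-2-hydroxy-3,3-dimethylcyclobutyl acetate
Conditions: immobilised Burkholderia cepacia lipase, vinyl acetate, t-BuOMe, 35 °C, stopped just before half conversion; chromatography
Reagents that add atoms: vinyl acetate, C=COC(C)=O
Why: Lipase-catalysed kinetic resolution by irreversible transesterification; only the secondary hydroxyl, which in the cis-diol lies on the ring face opposite the aryl group, can be acylated. With C1' as the large and the C3' methylene as the medium substituent, the (R)-carbinol is expected to react, and the fixed cis relationship transfers this choice to the tertiary centre C1'. The absolute configuration of 11 would be verified by Mosher ester analysis of the derived diol or by X-ray crystallography.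

**Step 6**
Reactants: 11 (1R,2R)-2-(2,5-dimethoxyphenyl)-2-hydroxy-3,3-dimethylcyclobutyl acetate
Product: 12 (1R,2R)-1-(2,5-dimethoxyphenyl)-4,4-dimethylcyclobutane-1,2-diol
Conditions: K2CO3 (cat.), MeOH, 0 °C → rt
Reagents that add atoms: none
Why: Base-catalysed transesterification removes the acetate; no bond to either stereocentre is touched.

**Step 7**
Reactants: 12 (1R,2R)-1-(2,5-dimethoxyphenyl)-4,4-dimethylcyclobutane-1,2-diol
Product: 14 O-[(1R,2R)-2-(2,5-dimethoxyphenyl)-2-hydroxy-3,3-dimethylcyclobutyl] N-phenylcarbamothioate, via monosodium alkoxide 13 (not isolated)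
Conditions: NaH (1.05 equiv), THF, 0 °C; PhNCS, 0 °C → rt; AcOH quench
Reagents that add atoms: phenyl isothiocyanate, S=C=Nc1ccccc1
Why: The less hindered secondary alkoxide adds to the isothiocyanate (thiocarbamate formation). This thiocarbonyl derivative is preferred to an O-aryl thionocarbonate or an imidazolide because it has no leaving group that the cis tertiary hydroxyl could displace to close a cyclic thionocarbonate, whose radical cleavage would break the tertiary benzylic C1'–O bond.

**Step 8**
Reactants: 14 O-[(1R,2R)-2-(2,5-dimethoxyphenyl)-2-hydroxy-3,3-dimethylcyclobutyl] N-phenylcarbamothioate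
Product: 15 (R)-1-(2,5-dimethoxyphenyl)-2,2-dimethylcyclobutan-1-ol
Conditions: Bu3SnH, AIBN (cat.), toluene, 85 °C
Reagents that add atoms: none
Why: Barton–McCombie deoxygenation in its N-phenylthiocarbamate variant: the stannyl radical adds to sulfur, the C4'–O bond fragments to a secondary cyclobutyl radical, and hydrogen transfer from Bu3SnH gives the methylene. A cyclobutyl radical does not ring-open, a 1,2-aryl shift would need a bicyclo[2.1.0]pentane-like bridged intermediate, and C1' is not involved, so its configuration is retained.

**Step 9**
Reactants: 15 (R)-1-(2,5-dimethoxyphenyl)-2,2-dimethylcyclobutan-1-ol; 16 angelic acid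
Product: 19 (R)-1-(2,5-dimethoxyphenyl)-2,2-dimethylcyclobutyl (Z)-2-methylbut-2-enoate, via angeloyl chloride 17 (not isolated), via lithium cyclobutanolate 18 (not isolated)
Conditions: 16, 1-chloro-N,N,2-trimethylprop-1-en-1-amine, CH2Cl2, 0 °C → rt; separately 15, n-BuLi (1.0 equiv), THF, −78 °C; combine, −78 → 0 °C
Reagents that add atoms: none
Why: O-Acylation of a preformed lithium alkoxide by an acid chloride is the standard method for hindered tertiary alcohols, and C1'–O is not broken, so the configuration is retained. The acid chloride is made with the neutral α-chloroenamine (no HCl) and used cold without amine or pyridine catalysts, the conditions under which the Z geometry is most likely to survive. The ester is installed here because the ring is still a robust dimethoxybenzene and because it blocks the alkoxy-radical ring opening that a free 1-arylcyclobutanol would suffer with tetravalent cerium in step 10.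

**Step 10**
Reactants: 19 (R)-1-(2,5-dimethoxyphenyl)-2,2-dimethylcyclobutyl (Z)-2-methylbut-2-enoate
Product: 20 (R)-1-(3,6-dioxocyclohexa-1,4-dien-1-yl)-2,2-dimethylcyclobutyl (Z)-2-methylbut-2-enoate
Conditions: (NH4)2Ce(NO3)6 (2.5 equiv), MeCN/H2O, 0 °C, short reaction time
Reagents that add atoms: water, O
Why: Oxidative demethylation of a 1,4-dimethoxybenzene to the 1,4-benzoquinone by tetravalent cerium, with the quinone oxygens coming from water. The electron-poor angelate alkene is not oxidised, and the short, cold reaction limits acid-promoted ionisation of the tertiary ester, which becomes far less prone to ionise once the ring is a quinone.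

**Step 11**
Reactants: 21 succinic anhydride
Product: 22 2,5-bis(trimethylsilyloxy)furan
Conditions: Me3SiCl, Et3N, ZnCl2 (cat.), MeCN, rt; distillation
Reagents that add atoms: chlorotrimethylsilane, C[Si](C)(C)Cl
Why: Double enol silylation of the anhydride gives the aromatic bis(silyloxy)furan; it is moisture-sensitive and is distilled and used directly.

**Step 12**
Reactants: 20 (R)-1-(3,6-dioxocyclohexa-1,4-dien-1-yl)-2,2-dimethylcyclobutyl (Z)-2-methylbut-2-enoate; 22 2,5-bis(trimethylsilyloxy)furan
Product: 25 (R)-1-(5,8-dihydroxy-1,4-dioxo-1,4-dihydronaphthalen-2-yl)-2,2-dimethylcyclobutyl (Z)-2-methylbut-2-enoate, via oxa-bridged Diels–Alder adduct 23 (not isolated), via 4a,8a-dihydro tetraone tautomer 24 (not isolated)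
Conditions: CH2Cl2, −40 °C → rt; then 1 M HCl, THF, rt
Reagents that add atoms: none
Why: Diels–Alder reaction of the very electron-rich furan with the quinone at its unsubstituted double bond (the other is shielded by the quaternary C1') gives adduct 23; the bridging ketal collapses with loss of hexamethyldisiloxane to tetraone 24, which enolises to the naphthazarin. No oxidant or deprotection is needed, the diene is symmetrical, and the four transient stereocentres vanish on aromatisation while C1' is untouched.

## Compound list

1 | 2,2-dimethylpent-4-enoic acid | C=CCC(C)(C)C(=O)O | starting material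
2 | 2,2-dimethylpent-4-enoyl chloride | C=CCC(C)(C)C(=O)Cl | intermediate (not isolated)
3 | N-methoxy-N,2,2-trimethylpent-4-enamide | C=CCC(C)(C)C(=O)N(C)OC | intermediate
4 | 1-bromo-2,5-dimethoxybenzene | COc1ccc(OC)c(Br)c1 | starting material
5 | (2,5-dimethoxyphenyl)lithium | [Li]c1cc(OC)ccc1OC | intermediate (not isolated)
6 | lithium 1-(2,5-dimethoxyphenyl)-1-[methoxy(methyl)amino]-2,2-dimethylpent-4-en-1-olate (racemic) | [Li]OC(c1cc(OC)ccc1OC)(N(C)OC)C(C)(C)CC=C | intermediate (not isolated)
7 | 1-(2,5-dimethoxyphenyl)-2,2-dimethylpent-4-en-1-one | C=CCC(C)(C)C(=O)c1cc(OC)ccc1OC | intermediate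
8 | 1-(2,5-dimethoxyphenyl)-2,2-dimethyl-3-(1,2,4-trioxolan-3-yl)propan-1-one (racemic) | O=C(c1cc(OC)ccc1OC)C(C)(C)CC1OCOO1 | intermediate (not isolated)
9 | 4-(2,5-dimethoxyphenyl)-3,3-dimethyl-4-oxobutanal | O=CCC(C)(C)C(=O)c1cc(OC)ccc1OC | intermediate
10 | cis-1-(2,5-dimethoxyphenyl)-4,4-dimethylcyclobutane-1,2-diol, racemate of (1R,2R) and (1S,2S); the (1R,2R) form is drawn | O[C@]1(c2cc(OC)ccc2OC)[C@H](O)CC1(C)C | intermediate
11 | (1R,2R)-2-(2,5-dimethoxyphenyl)-2-hydroxy-3,3-dimethylcyclobutyl acetate | O[C@]1(c2cc(OC)ccc2OC)[C@H](OC(C)=O)CC1(C)C | intermediate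
12 | (1R,2R)-1-(2,5-dimethoxyphenyl)-4,4-dimethylcyclobutane-1,2-diol | O[C@]1(c2cc(OC)ccc2OC)[C@H](O)CC1(C)C | intermediate
13 | sodium (1R,2R)-2-(2,5-dimethoxyphenyl)-2-hydroxy-3,3-dimethylcyclobutan-1-olate | O[C@]1(c2cc(OC)ccc2OC)[C@H](O[Na])CC1(C)C | intermediate (not isolated)
14 | O-[(1R,2R)-2-(2,5-dimethoxyphenyl)-2-hydroxy-3,3-dimethylcyclobutyl] N-phenylcarbamothioate | O[C@]1(c2cc(OC)ccc2OC)[C@H](OC(=S)Nc2ccccc2)CC1(C)C | intermediate
15 | (R)-1-(2,5-dimethoxyphenyl)-2,2-dimethylcyclobutan-1-ol | O[C@]1(c2cc(OC)ccc2OC)CCC1(C)C | intermediate
16 | angelic acid, (Z)-2-methylbut-2-enoic acid | C/C=C(/C)C(=O)O | starting material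
17 | (Z)-2-methylbut-2-enoyl chloride (angeloyl chloride) | C/C=C(/C)C(=O)Cl | intermediate (not isolated)
18 | lithium (R)-1-(2,5-dimethoxyphenyl)-2,2-dimethylcyclobutan-1-olate | [Li]O[C@]1(c2cc(OC)ccc2OC)CCC1(C)C | intermediate (not isolated)
19 | (R)-1-(2,5-dimethoxyphenyl)-2,2-dimethylcyclobutyl (Z)-2-methylbut-2-enoate | C/C=C(/C)C(=O)O[C@]1(c2cc(OC)ccc2OC)CCC1(C)C | intermediate
20 | (R)-1-(3,6-dioxocyclohexa-1,4-dien-1-yl)-2,2-dimethylcyclobutyl (Z)-2-methylbut-2-enoate | C/C=C(/C)C(=O)O[C@]1(C2=CC(=O)C=CC2=O)CCC1(C)C | intermediate
21 | succinic anhydride | O=C1CCC(=O)O1 | starting material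
22 | 2,5-bis(trimethylsilyloxy)furan | C[Si](C)(C)Oc1ccc(O[Si](C)(C)C)o1 | intermediate
23 | (R)-1-[5,8-dioxo-1,4-bis(trimethylsilyloxy)-1,4,4a,5,8,8a-hexahydro-1,4-epoxynaphthalen-6-yl]-2,2-dimethylcyclobutyl (Z)-2-methylbut-2-enoate (mixture of diastereomers at C1, C4, C4a and C8a) | C/C=C(/C)C(=O)O[C@]1(C2=CC(=O)C3C(C2=O)C2(O[Si](C)(C)C)C=CC3(O[Si](C)(C)C)O2)CCC1(C)C | intermediate (not isolated)
24 | (R)-1-(1,4,5,8-tetraoxo-1,4,4a,5,8,8a-hexahydronaphthalen-2-yl)-2,2-dimethylcyclobutyl (Z)-2-methylbut-2-enoate (mixture at C4a and C8a) | C/C=C(/C)C(=O)O[C@]1(C2=CC(=O)C3C(C2=O)C(=O)C=CC3=O)CCC1(C)C | intermediate (not isolated)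
25 | (R)-1-(5,8-dihydroxy-1,4-dioxo-1,4-dihydronaphthalen-2-yl)-2,2-dimethylcyclobutyl (Z)-2-methylbut-2-enoate | C/C=C(/C)C(=O)O[C@]1(C2=CC(=O)c3c(O)ccc(O)c3C2=O)CCC1(C)C | target

## Step count and least certain steps

Total step count: 12. Longest linear sequence: 11 steps (steps 1–10 and 12); step 11 is a one-step side branch.

**Step 4 (key step).** The most likely failure is reduction without ring closure. The 4-exo addition builds a strained ring and is reversible at the stage of the oxygen-centred radical. The aryl–carbonyl conjugation in 9 is twisted by the ortho-methoxy group and the quaternary C2', so ketyl formation may be slow. Intermolecular coupling competes unless dilution is high.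

Fallback: the same C1'–C4' bond is closed photochemically by a Norrish–Yang cyclisation, setting out from 9 and rejoining at 10. The aldehyde alone is reduced (NaBH4, MeOH, −78 °C; the neopentyl-type aryl ketone is inert) to 1-(2,5-dimethoxyphenyl)-4-hydroxy-2,2-dimethylbutan-1-one F1. This is silylated (t-BuMe2SiCl, imidazole, DMF) to 4-(tert-butyldimethylsilyloxy)-1-(2,5-dimethoxyphenyl)-2,2-dimethylbutan-1-one F2. Irradiation (λ > 300 nm, degassed MeCN) lets the excited aryl ketone abstract the oxygen-activated γ-hydrogen at C4'. The 1,4-biradical closes to cis-2-(tert-butyldimethylsilyloxy)-1-(2,5-dimethoxyphenyl)-4,4-dimethylcyclobutan-1-ol F3, and the two α-methyl groups disfavour the competing fragmentation. Desilylation (Bu4NF, THF) gives racemic diol 10; any trans isomer is separated. The limits of this fallback are the less reactive excited state of a dimethoxyphenyl ketone and possible hydrogen abstraction from the ortho-methoxy group.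

**Step 5.** The most likely failure is slow or poorly selective acylation, because the carbinol sits next to a fully substituted carbon bearing a bulky aryl group. The sense of selection may also be opposite to the one assumed; in that case the recovered diol is carried on and step 6 is dropped.

Fallback: classical resolution through diastereomers, setting out from 10 and rejoining at 12. The secondary hydroxyl is esterified with (S)-2-methoxy-2-phenylacetic acid (EDC·HCl, cat. DMAP, CH2Cl2, 0 °C). The two diastereomeric esters are separated by chromatography or crystallisation. The ester of the wanted diol, (1R,2R)-2-(2,5-dimethoxyphenyl)-2-hydroxy-3,3-dimethylcyclobutyl (S)-2-methoxy-2-phenylacetate F4, is cleaved with K2CO3 in MeOH to give 12.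

**Step 7 (with step 8).** The most likely failure is participation of the cis tertiary hydroxyl: thiocarbamoylation at the wrong oxygen, or transfer between the oxygens under the basic conditions. The thiocarbamate may also revert thermally to diol and isothiocyanate before the radical chain takes hold.

Fallback: the tertiary hydroxyl is masked before thioacylation, setting out from acetate 11 and rejoining at 15, so that steps 6–8 are replaced. Silylation (Et3SiOTf, 2,6-lutidine, CH2Cl2) gives (1R,2R)-2-(2,5-dimethoxyphenyl)-3,3-dimethyl-2-(triethylsilyloxy)cyclobutyl acetate F5. Reductive removal of the acetate (i-Bu2AlH, CH2Cl2, −78 °C, chosen to avoid base-induced silyl migration) gives (1R,2R)-2-(2,5-dimethoxyphenyl)-3,3-dimethyl-2-(triethylsilyloxy)cyclobutan-1-ol F6. Thioacylation (PhOC(S)Cl, pyridine, cat. DMAP) gives O-[(1R,2R)-2-(2,5-dimethoxyphenyl)-3,3-dimethyl-2-(triethylsilyloxy)cyclobutyl] O-phenyl carbonothioate F7, which has no free neighbouring hydroxyl. Barton–McCombie reduction (Bu3SnH, AIBN, toluene, 85 °C) gives (R)-[1-(2,5-dimethoxyphenyl)-2,2-dimethylcyclobutoxy]triethylsilane F8, and Bu4NF in THF then liberates 15.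

**Step 9.** The most likely failures are no acylation at the congested tertiary alkoxide, and loss of the Z geometry or of conjugation. The alkoxide can deprotonate the acid chloride at its γ-methyl group (vinylketene pathway), and chloride can add reversibly to the activated acyl species.

Fallback: the double bond is built on the ester by a Z-selective olefination, setting out from 15 (as alkoxide 18) and rejoining at 19. Acylation with 2-[bis(2,2,2-trifluoroethoxy)phosphoryl]propanoyl chloride, an acyl donor with no alkene to isomerise, gives (R)-1-(2,5-dimethoxyphenyl)-2,2-dimethylcyclobutyl 2-[bis(2,2,2-trifluoroethoxy)phosphoryl]propanoate F9 (both epimers at the phosphonate carbon). Still–Gennari olefination (KN(SiMe3)2, 18-crown-6, THF, −78 °C; acetaldehyde) places the new methyl group cis to the ester carbonyl and gives 19.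

**Step 12.** The most likely failures are electron transfer or conjugate addition between the electron-rich furan and the quinone instead of cycloaddition, and ionisation of the C1' ester during acidic desilylation, when the ring that carries it passes through hydroquinone-type tautomers.

Fallback: ring B is annulated by a Diels–Alder/Alder–Rickert sequence with a carbocyclic diene, setting out from 20 and rejoining at 25. 1,4-Bis(trimethylsilyloxy)cyclohexa-1,3-diene F10, the bis(silyl enol ether) of cyclohexane-1,4-dione, adds to the unsubstituted double bond of 20 (toluene, rt) and gives (R)-1-[5,8-dioxo-1,4-bis(trimethylsilyloxy)-1,4,4a,5,8,8a-hexahydro-1,4-ethanonaphthalen-6-yl]-2,2-dimethylcyclobutyl (Z)-2-methylbut-2-enoate F11. Enolisation and oxidation (Et3N, then Ag2O) give (R)-1-[5,8-dioxo-1,4-bis(trimethylsilyloxy)-1,4,5,8-tetrahydro-1,4-ethanonaphthalen-6-yl]-2,2-dimethylcyclobutyl (Z)-2-methylbut-2-enoate F12. Heating in toluene expels ethene in a retro-Diels–Alder step and gives (R)-1-[1,4-dioxo-5,8-bis(trimethylsilyloxy)-1,4-dihydronaphthalen-2-yl]-2,2-dimethylcyclobutyl (Z)-2-methylbut-2-enoate F13. The aryl silyl ethers then hydrolyse in moist MeOH without acid to give 25.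

## Further compounds

F1 | step 4 | 1-(2,5-dimethoxyphenyl)-4-hydroxy-2,2-dimethylbutan-1-one | OCCC(C)(C)C(=O)c1cc(OC)ccc1OC
F2 | step 4 | 4-(tert-butyldimethylsilyloxy)-1-(2,5-dimethoxyphenyl)-2,2-dimethylbutan-1-one | CC(C)(C)[Si](C)(C)OCCC(C)(C)C(=O)c1cc(OC)ccc1OC
F3 | step 4 | cis-2-(tert-butyldimethylsilyloxy)-1-(2,5-dimethoxyphenyl)-4,4-dimethylcyclobutan-1-ol (racemic; (1R,2R) form drawn) | O[C@]1(c2cc(OC)ccc2OC)[C@H](O[Si](C)(C)C(C)(C)C)CC1(C)C
F4 | step 5 | (1R,2R)-2-(2,5-dimethoxyphenyl)-2-hydroxy-3,3-dimethylcyclobutyl (S)-2-methoxy-2-phenylacetate | O[C@]1(c2cc(OC)ccc2OC)[C@H](OC(=O)[C@@H](OC)c2ccccc2)CC1(C)C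
F5 | step 7 | (1R,2R)-2-(2,5-dimethoxyphenyl)-3,3-dimethyl-2-(triethylsilyloxy)cyclobutyl acetate | CC[Si](CC)(CC)O[C@]1(c2cc(OC)ccc2OC)[C@H](OC(C)=O)CC1(C)C
F6 | step 7 | (1R,2R)-2-(2,5-dimethoxyphenyl)-3,3-dimethyl-2-(triethylsilyloxy)cyclobutan-1-ol | CC[Si](CC)(CC)O[C@]1(c2cc(OC)ccc2OC)[C@H](O)CC1(C)C
F7 | step 7 | O-[(1R,2R)-2-(2,5-dimethoxyphenyl)-3,3-dimethyl-2-(triethylsilyloxy)cyclobutyl] O-phenyl carbonothioate | CC[Si](CC)(CC)O[C@]1(c2cc(OC)ccc2OC)[C@H](OC(=S)Oc2ccccc2)CC1(C)C
F8 | step 7 | (R)-[1-(2,5-dimethoxyphenyl)-2,2-dimethylcyclobutoxy]triethylsilane | CC[Si](CC)(CC)O[C@]1(c2cc(OC)ccc2OC)CCC1(C)C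
F9 | step 9 | (R)-1-(2,5-dimethoxyphenyl)-2,2-dimethylcyclobutyl 2-[bis(2,2,2-trifluoroethoxy)phosphoryl]propanoate | CC(C(=O)O[C@]1(c2cc(OC)ccc2OC)CCC1(C)C)P(=O)(OCC(F)(F)F)OCC(F)(F)F
F10 | step 12 | 1,4-bis(trimethylsilyloxy)cyclohexa-1,3-diene | C[Si](C)(C)OC1=CC=C(O[Si](C)(C)C)CC1
F11 | step 12 | (R)-1-[5,8-dioxo-1,4-bis(trimethylsilyloxy)-1,4,4a,5,8,8a-hexahydro-1,4-ethanonaphthalen-6-yl]-2,2-dimethylcyclobutyl (Z)-2-methylbut-2-enoate | C/C=C(/C)C(=O)O[C@]1(C2=CC(=O)C3C(C2=O)C2(O[Si](C)(C)C)C=CC3(O[Si](C)(C)C)CC2)CCC1(C)C
F12 | step 12 | (R)-1-[5,8-dioxo-1,4-bis(trimethylsilyloxy)-1,4,5,8-tetrahydro-1,4-ethanonaphthalen-6-yl]-2,2-dimethylcyclobutyl (Z)-2-methylbut-2-enoate | C/C=C(/C)C(=O)O[C@]1(C2=CC(=O)C3=C(C2=O)C2(O[Si](C)(C)C)C=CC3(O[Si](C)(C)C)CC2)CCC1(C)C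
F13 | step 12 | (R)-1-[1,4-dioxo-5,8-bis(trimethylsilyloxy)-1,4-dihydronaphthalen-2-yl]-2,2-dimethylcyclobutyl (Z)-2-methylbut-2-enoate | C/C=C(/C)C(=O)O[C@]1(C2=CC(=O)c3c(O[Si](C)(C)C)ccc(O[Si](C)(C)C)c3C2=O)CCC1(C)C
A1 | alternative 1 | (R)-2-[2,2-dimethyl-1-(triethylsilyloxy)cyclobutyl]-5,8-dimethoxynaphthalene-1,4-dione | CC[Si](CC)(CC)O[C@]1(C2=CC(=O)c3c(OC)ccc(OC)c3C2=O)CCC1(C)C
A2 | alternative 1 | 8-{[(R)-2,2-dimethyl-1-(triethylsilyloxy)cyclobutyl]ethynyl}-8-hydroxy-2,5-dimethoxybicyclo[4.2.0]octa-1,3,5-trien-7-one (either configuration at C8) | CC[Si](CC)(CC)O[C@]1(C#CC2(O)C(=O)c3c(OC)ccc(OC)c32)CCC1(C)C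
A3 | alternative 1 | (R)-[(1-ethynyl-2,2-dimethylcyclobutyl)oxy]triethylsilane | CC[Si](CC)(CC)O[C@]1(C#C)CCC1(C)C
A4 | alternative 2 | (R)-1-(5,8-dimethoxy-1,4-dihydro-1,4-epoxynaphthalen-2-yl)-2,2-dimethylcyclobutyl (Z)-2-methylbut-2-enoate (both bridgehead epimers) | C/C=C(/C)C(=O)O[C@]1(C2=CC3OC2c2c(OC)ccc(OC)c23)CCC1(C)C
A5 | alternative 2 | (R)-1-(furan-3-yl)-2,2-dimethylcyclobutyl (Z)-2-methylbut-2-enoate | C/C=C(/C)C(=O)O[C@]1(c2ccoc2)CCC1(C)C
A6 | alternative 2 | 3,6-dimethoxy-2-(trimethylsilyl)phenyl trifluoromethanesulfonate | COc1ccc(OC)c([Si](C)(C)C)c1OS(=O)(=O)C(F)(F)F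
A7 | alternative 3 | (R)-2-[2,2-dimethyl-1-(triethylsilyloxy)cyclobutyl]-4-methoxy-5,8-bis(methoxymethoxy)naphthalen-1-ol | CC[Si](CC)(CC)O[C@]1(c2cc(OC)c3c(OCOC)ccc(OCOC)c3c2O)CCC1(C)C
A8 | alternative 3 | pentacarbonyl{[2,5-bis(methoxymethoxy)phenyl](methoxy)methylidene}chromium (zerovalent chromium) | COC(c1cc(OCOC)ccc1OCOC)=[Cr](=C=O)(=C=O)(=C=O)(=C=O)=C=O
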